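I counted turnovers. Each flask was charged with 20.0 mM of free catalyst, so target divided by that charge gave the turnover number, and I wanted it for the summer run.

all flasks: free catalyst 20.0 mM
- dusk: substrate 250 mM; partner 250 mM
- winter: substrate 130 mM; partner 130 mM
- noon: substrate 750 mM; partner 250 mM
- dawn: substrate 250 mM; partner 500 mM
- summer: substrate 1200 mM; partner 1200 mM; time 65 min

- dusk run (time / min: [target] / mM): 11: 55.6; 22: 104.6; 32: 137.8; 43: 168.0; 54: 188.1; 65: 203.5
- winter run (time / min: [target] / mM): 11: 30.1; 22: 55.4; 32: 72.0; 43: 86.5; 54: 97.4; 65: 103.4
- noon run (time / min: [target] / mM): 11: 59.1; 22: 107.8; 32: 140.7; 43: 169.1; 54: 191.3; 65: 207.2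
- dawn run (time / min: [target] / mM): 11: 72.1; 22: 132.2; 32: 171.1; 43: 201.2; 54: 221.4; 65: 232.9

(readings scatter by 0.8 mM)

* the power of [partner] that the first rate follows, about the charge of the dusk run; measure it at two percent of substrate made into target
* the power of [substrate] that the first rate follows, about the charge of the dusk run; measure it at two percent of substrate made into target (one fixed amount of target, the same in the runs compared)
* the winter run starts with 120 mM less of substrate and of partner than the dusk run, and with no target. Compared where both hold the same amount of substrate, once fifteen percent of what the winter run was charged with has turned into target, is the winter run faster, slower or alike (within a tenth)?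
* target in the summer run at 65 min, as a share of the substrate charged

- Overall: substrate + partner -> target, with free catalyst as catalyst.
- Constant volume, constant temperature.
- What is held in complexes is read along with the free species.
- An order is taken over about fifteen percent of the charge, up and down.

By 65 min the dusk run had made 10.2 turnovers of the 12.5 its substrate offered, and I called turnovers made over turnovers offered the turnover fill, here 81.4%. The winter run stood at 79.5% at that time, and going from winter to dusk multiplied the charge by 1.92 and the turnovers by 1.97. The first readings of the same pair put the two orders together at 0.938, so I carried the dusk fill to the summer run, which gave 48.8 of its 60.0 turnovers. At the comparison point the dusk run holds the same substrate and partner as the winter run, with 6.00 more turnovers behind it, and since the two fills read at 65 min stood 1.9 percentage points apart I wrote alike.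

The forecast gave 0.5 for the order in [partner], 0.25 for the order in [substrate], slower for the winter run, “a borderline call”, and 46% for the summer run, which differs from my fill.

The flask gave 0.48 and 0.41 for those orders, alike for the winter run at a rate ratio of 0.99, and 74.5% for the summer run.

    free catalyst + substrate → loaded catalyst + by-product (9.060 M⁻¹ min⁻¹)
    loaded catalyst + partner → target + free catalyst (2.184 M⁻¹ min⁻¹)
    2 free catalyst ⇌ resting dimer, settled at all times (117.0 M⁻¹)
    substrate + partner ⇌ idle substrate-reagent adduct, settled at all times (0.9850 M⁻¹)

The summer run made 44.7 turnovers, fewer than the 48.8 that my fill of 81.4% had given. The summer run without the idle substrate-reagent adduct reached 85.8%, so that adduct cost the summer run 6.76 turnovers; K2 times the substrate charge is 1.18 there, more than the 0.246 of the dusk run. The winter run reached 3.25 turnovers, half of those offered, at 27.7 min, while the dusk fill went from 41.8% at 22 min to 55.1% at 32 min.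

(All runs were generated by integration for an exercise; noise was put on by code.)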